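## Retrosynthetic overview

1. Giganteone A comes from its octamethyl ether. All eight phenols travel as methyl ethers and are freed together in the last step.
2. Key disconnection: the Cα–Cβ bond next to the 2,6-dioxygenated benzoyl group. It is made by a directed aldol addition of the lithium enolate of 2,6-dimethoxyacetophenone to a fully elaborated biaryl heptanal, followed by dehydration and hydrogenation.
3. The second nonanoyl chain is cut the same way one stage earlier, from the enolate of a biaryl methyl ketone and 7-(3,4-dimethoxyphenyl)heptanal.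
4. The biaryl methyl ketone comes from a Suzuki coupling of two small arenes. The aldehyde and the boronate both derive from one alcohol (Wittig of veratraldehyde with a C6 ylide), and the bromoketone derives from 2,6-dimethoxyacetophenone.
5. No ring is formed. All four benzene rings are bought (2 × veratraldehyde, 2 × 2,6-dimethoxyacetophenone).

Assumption: the target SMILES carries no stereodescriptor. The molecule has no stereocentre, and its biaryl axis has only two ortho substituents, so it is not configurationally stable. The target is therefore one achiral compound and no stereocontrol is needed.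

## Route

Step 1
Reactants: 1 6-bromohexanoic acid
Product: 2 (5-carboxypentyl)triphenylphosphonium bromide
Conditions: PPh3 (1.05 equiv), MeCN, reflux, 24 h
Reagents that add atoms: triphenylphosphine, c1ccc(cc1)P(c1ccccc1)c1ccccc1
Why: SN2 quaternisation of PPh3 by an unhindered primary bromide is clean, and the phosphonium salt crystallises out.

Step 2
Reactants: 2 (5-carboxypentyl)triphenylphosphonium bromide; 3 3,4-dimethoxybenzaldehyde (veratraldehyde)
Product: 5 7-(3,4-dimethoxyphenyl)hept-6-enoic acid (E/Z mixture), via carboxylate ylide 4 (not isolated)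
Conditions: KOtBu (2.1 equiv), THF, 0 °C; then 3, 0 °C → rt; 1 M HCl work-up
Reagents that add atoms: none
Why: This is a Wittig olefination of a non-enolisable aromatic aldehyde with the dianionic carboxylate ylide, and the E/Z ratio does not matter because the alkene is hydrogenated next.

Step 3
Reactants: 5 7-(3,4-dimethoxyphenyl)hept-6-enoic acid
Product: 6 7-(3,4-dimethoxyphenyl)heptanoic acid
Conditions: H2 (1 atm), 10% Pd/C, EtOAc, rt
Reagents that add atoms: none
Why: Catalytic hydrogenation of a styrenic alkene is fast, and the methyl ethers and the acid are inert.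

Step 4
Reactants: 6 7-(3,4-dimethoxyphenyl)heptanoic acid
Product: 7 7-(3,4-dimethoxyphenyl)heptan-1-ol
Conditions: LiAlH4, THF, 0 °C → reflux; Fieser work-up
Reagents that add atoms: none
Why: Hydride reduction of the carboxylic acid gives the primary alcohol, and no other reducible group is present.

Step 5
Reactants: 7 7-(3,4-dimethoxyphenyl)heptan-1-ol
Product: 8 7-(3,4-dimethoxyphenyl)heptanal
Conditions: Dess–Martin periodinane, CH2Cl2, rt
Reagents that add atoms: none
Why: The Dess–Martin oxidation stops cleanly at the aldehyde and leaves the electron-rich arene untouched.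

Step 6
Reactants: 7 7-(3,4-dimethoxyphenyl)heptan-1-ol
Product: 9 7-(2-bromo-4,5-dimethoxyphenyl)heptan-1-ol
Conditions: NBS (1.0 equiv), MeCN, 0 °C → rt, dark
Reagents that add atoms: N-bromosuccinimide, O=C1CCC(=O)N1Br
Why: Electrophilic aromatic bromination of a 4-alkylveratrole goes to the position para to one OMe and ortho to the alkyl chain, which is the only doubly activated and unhindered site.

Step 7
Reactants: 9 7-(2-bromo-4,5-dimethoxyphenyl)heptan-1-ol
Product: 10 {[7-(2-bromo-4,5-dimethoxyphenyl)heptyl]oxy}(tert-butyl)dimethylsilane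
Conditions: TBSCl, imidazole, DMF, rt
Reagents that add atoms: tert-butyldimethylsilyl chloride, CC(C)(C)[Si](C)(C)Cl
Why: Standard silyl-ether protection masks the future aldehyde carbon through the organolithium, palladium and enolate chemistry that follows.

Step 8
Reactants: 10 {[7-(2-bromo-4,5-dimethoxyphenyl)heptyl]oxy}(tert-butyl)dimethylsilane
Product: 12 tert-butyl({7-[4,5-dimethoxy-2-(4,4,5,5-tetramethyl-1,3,2-dioxaborolan-2-yl)phenyl]heptyl}oxy)dimethylsilane, via aryllithium 11 (not isolated)
Conditions: n-BuLi (1.1 equiv), THF, −78 °C; then iPrOBpin, −78 °C → rt; H2O quench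
Reagents that add atoms: 2-isopropoxy-4,4,5,5-tetramethyl-1,3,2-dioxaborolane, CC(C)OB1OC(C)(C)C(C)(C)O1
Why: Bromine–lithium exchange followed by borylation is fast at −78 °C, and no electrophilic or acidic group is present in 10.

Step 9
Reactants: 13 1-(2,6-dimethoxyphenyl)ethan-1-one (2,6-dimethoxyacetophenone)
Product: 14 1-(3-bromo-2,6-dimethoxyphenyl)ethan-1-one
Conditions: NBS (1.0 equiv), MeCN, rt, dark
Reagents that add atoms: N-bromosuccinimide, O=C1CCC(=O)N1Br
Why: In this electrophilic aromatic bromination C3 is ortho/para to both methoxy groups and meta to the acetyl group, so all directing effects agree and the first bromine slows a second substitution.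

Step 10
Reactants: 12 aryl pinacol boronate; 14 1-(3-bromo-2,6-dimethoxyphenyl)ethan-1-one
Product: 15 1-[3-(2-{7-[(tert-butyldimethylsilyl)oxy]heptyl}-4,5-dimethoxyphenyl)-2,6-dimethoxyphenyl]ethan-1-one
Conditions: Pd(OAc)2 (3 mol%), SPhos (6 mol%), K3PO4 (3 equiv), toluene/H2O 10:1, 90 °C
Reagents that add atoms: none
Why: Suzuki–Miyaura coupling with the SPhos catalyst handles a di-ortho-substituted, electron-rich biaryl, and the ketone and TBS ether tolerate aqueous phosphate.

Step 11
Reactants: 15 biaryl methyl ketone; 8 7-(3,4-dimethoxyphenyl)heptanal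
Product: 17 1-[3-(2-{7-[(tert-butyldimethylsilyl)oxy]heptyl}-4,5-dimethoxyphenyl)-2,6-dimethoxyphenyl]-9-(3,4-dimethoxyphenyl)-3-hydroxynonan-1-one (racemic), via lithium enolate 16 (not isolated)
Conditions: LDA (1.1 equiv), THF, −78 °C, 45 min; then 8 (1.3 equiv), −78 °C, 1 h; AcOH/THF quench at −78 °C
Reagents that add atoms: none
Why: In this directed aldol addition the hindered methyl ketone is fully converted to its only possible enolate before the enolisable aldehyde is added, and the new carbinol centre forms racemic and is erased in step 12.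

Step 12
Reactants: 17 β-hydroxy ketone
Product: 19 (E)-1-[3-(2-{7-[(tert-butyldimethylsilyl)oxy]heptyl}-4,5-dimethoxyphenyl)-2,6-dimethoxyphenyl]-9-(3,4-dimethoxyphenyl)non-2-en-1-one, via mesylate 18 (not isolated)
Conditions: MsCl, Et3N, CH2Cl2, 0 °C; then DBU, 0 °C → rt
Reagents that add atoms: none
Why: Mesylation followed by E1cB elimination of a β-sulfonyloxy ketone gives the conjugated E-enone without retro-aldol cleavage.

Step 13
Reactants: 19 (E)-enone
Product: 20 1-[3-(2-{7-[(tert-butyldimethylsilyl)oxy]heptyl}-4,5-dimethoxyphenyl)-2,6-dimethoxyphenyl]-9-(3,4-dimethoxyphenyl)nonan-1-one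
Conditions: H2 (1 atm), 10% Pd/C, EtOAc, rt
Reagents that add atoms: none
Why: Catalytic hydrogenation saturates the enone C=C, while the twisted di-ortho-substituted aryl ketone and the TBS ether (in EtOAc) survive.

Step 14
Reactants: 20 saturated ketone TBS ether
Product: 21 9-(3,4-dimethoxyphenyl)-1-{3-[2-(7-hydroxyheptyl)-4,5-dimethoxyphenyl]-2,6-dimethoxyphenyl}nonan-1-one
Conditions: TBAF, THF, rt
Reagents that add atoms: none
Why: Fluoride-driven desilylation of a primary TBS ether leaves the ketone and the aryl ethers untouched.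

Step 15
Reactants: 21 keto alcohol
Product: 22 7-(2-{3-[9-(3,4-dimethoxyphenyl)nonanoyl]-2,4-dimethoxyphenyl}-4,5-dimethoxyphenyl)heptanal
Conditions: Dess–Martin periodinane, CH2Cl2, rt
Reagents that add atoms: none
Why: The Dess–Martin oxidation is neutral and mild, so the keto aldehyde forms without over-oxidation or enolisation.

Step 16 (key step)
Reactants: 13 1-(2,6-dimethoxyphenyl)ethan-1-one; 22 biaryl keto aldehyde
Product: 24 1-(2,6-dimethoxyphenyl)-9-(2-{3-[9-(3,4-dimethoxyphenyl)nonanoyl]-2,4-dimethoxyphenyl}-4,5-dimethoxyphenyl)-3-hydroxynonan-1-one (racemic), via lithium enolate 23 (not isolated)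
Conditions: 13 (1.5 equiv), LDA (1.45 equiv), THF, −78 °C, 45 min; then 22 (1.0 equiv), −78 °C, 1 h; AcOH/THF quench at −78 °C
Reagents that add atoms: none
Why: In this directed aldol addition the preformed enolate (no free LDA left) adds to the aldehyde at −78 °C far faster than it attacks or deprotonates the shielded di-ortho-methoxy aryl ketone of 22, and the new carbinol centre forms racemic and is erased in step 17.

Step 17
Reactants: 24 β-hydroxy ketone
Product: 26 (E)-1-(2,6-dimethoxyphenyl)-9-(2-{3-[9-(3,4-dimethoxyphenyl)nonanoyl]-2,4-dimethoxyphenyl}-4,5-dimethoxyphenyl)non-2-en-1-one, via mesylate 25 (not isolated)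
Conditions: MsCl, Et3N, CH2Cl2, 0 °C; then DBU, 0 °C → rt
Reagents that add atoms: none
Why: Mesylation and E1cB elimination work as in step 12, and the remote saturated ketone has no leaving group and stays unchanged.

Step 18
Reactants: 26 (E)-enone
Product: 27 giganteone A octamethyl ether, 1-(2,6-dimethoxyphenyl)-9-(2-{3-[9-(3,4-dimethoxyphenyl)nonanoyl]-2,4-dimethoxyphenyl}-4,5-dimethoxyphenyl)nonan-1-one
Conditions: H2 (1 atm), 10% Pd/C, EtOAc, rt
Reagents that add atoms: none
Why: Catalytic hydrogenation reduces only the conjugated C=C, because both hindered aryl ketones resist reduction under 1 atm of H2.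

Step 19
Reactants: 27 giganteone A octamethyl ether
Product: 29 giganteone A, via octakis(dibromoboryl) ether 28 (not isolated)
Conditions: BBr3 (16 equiv), CH2Cl2, −78 °C → rt, 16 h; ice-water quench, argon
Reagents that add atoms: none
Why: Lewis-acid ether cleavage with BBr3 is especially easy for veratrole-type ethers and for methoxy groups ortho to a carbonyl (chelation), the ketones only coordinate reversibly, and hydrolysis of the aryl borates frees the eight phenols.

## Compound list

1 | 6-bromohexanoic acid | OC(=O)CCCCCBr | starting material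
2 | (5-carboxypentyl)triphenylphosphonium bromide | OC(=O)CCCCC[P+](c1ccccc1)(c1ccccc1)c1ccccc1.[Br-] | intermediate
3 | 3,4-dimethoxybenzaldehyde | COc1ccc(C=O)cc1OC | starting material
4 | potassium 6-(triphenyl-λ5-phosphanylidene)hexanoate (carboxylate ylide, not isolated) | [K+].[O-]C(=O)CCCCC=P(c1ccccc1)(c1ccccc1)c1ccccc1 | intermediate
5 | 7-(3,4-dimethoxyphenyl)hept-6-enoic acid (E/Z mixture) | COc1ccc(C=CCCCCC(=O)O)cc1OC | intermediate
6 | 7-(3,4-dimethoxyphenyl)heptanoic acid | COc1ccc(CCCCCCC(=O)O)cc1OC | intermediate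
7 | 7-(3,4-dimethoxyphenyl)heptan-1-ol | COc1ccc(CCCCCCCO)cc1OC | intermediate
8 | 7-(3,4-dimethoxyphenyl)heptanal | COc1ccc(CCCCCCC=O)cc1OC | intermediate
9 | 7-(2-bromo-4,5-dimethoxyphenyl)heptan-1-ol | COc1cc(Br)c(CCCCCCCO)cc1OC | intermediate
10 | {[7-(2-bromo-4,5-dimethoxyphenyl)heptyl]oxy}(tert-butyl)dimethylsilane | COc1cc(Br)c(CCCCCCCO[Si](C)(C)C(C)(C)C)cc1OC | intermediate
11 | [2-(7-{[tert-butyl(dimethyl)silyl]oxy}heptyl)-4,5-dimethoxyphenyl]lithium (not isolated) | COc1cc([Li])c(CCCCCCCO[Si](C)(C)C(C)(C)C)cc1OC | intermediate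
12 | tert-butyl({7-[4,5-dimethoxy-2-(4,4,5,5-tetramethyl-1,3,2-dioxaborolan-2-yl)phenyl]heptyl}oxy)dimethylsilane | COc1cc(B2OC(C)(C)C(C)(C)O2)c(CCCCCCCO[Si](C)(C)C(C)(C)C)cc1OC | intermediate
13 | 1-(2,6-dimethoxyphenyl)ethan-1-one | CC(=O)c1c(OC)cccc1OC | starting material
14 | 1-(3-bromo-2,6-dimethoxyphenyl)ethan-1-one | CC(=O)c1c(OC)ccc(Br)c1OC | intermediate
15 | 1-[3-(2-{7-[(tert-butyldimethylsilyl)oxy]heptyl}-4,5-dimethoxyphenyl)-2,6-dimethoxyphenyl]ethan-1-one | CC(=O)c1c(OC)ccc(-c2cc(OC)c(OC)cc2CCCCCCCO[Si](C)(C)C(C)(C)C)c1OC | intermediate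
16 | lithium enolate of 15 (not isolated) | [Li]OC(=C)c1c(OC)ccc(-c2cc(OC)c(OC)cc2CCCCCCCO[Si](C)(C)C(C)(C)C)c1OC | intermediate
17 | aldol adduct of 15 and 8, 3-hydroxynonan-1-one (racemic) | COc1ccc(CCCCCCC(O)CC(=O)c2c(OC)ccc(-c3cc(OC)c(OC)cc3CCCCCCCO[Si](C)(C)C(C)(C)C)c2OC)cc1OC | intermediate
18 | methanesulfonate of 17 (racemic, not isolated) | COc1ccc(CCCCCCC(OS(C)(=O)=O)CC(=O)c2c(OC)ccc(-c3cc(OC)c(OC)cc3CCCCCCCO[Si](C)(C)C(C)(C)C)c2OC)cc1OC | intermediate
19 | (E)-enone from 17 | COc1ccc(CCCCCC/C=C/C(=O)c2c(OC)ccc(-c3cc(OC)c(OC)cc3CCCCCCCO[Si](C)(C)C(C)(C)C)c2OC)cc1OC | intermediate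
20 | saturated ketone TBS ether | COc1ccc(CCCCCCCCC(=O)c2c(OC)ccc(-c3cc(OC)c(OC)cc3CCCCCCCO[Si](C)(C)C(C)(C)C)c2OC)cc1OC | intermediate
21 | 9-(3,4-dimethoxyphenyl)-1-{3-[2-(7-hydroxyheptyl)-4,5-dimethoxyphenyl]-2,6-dimethoxyphenyl}nonan-1-one | COc1ccc(CCCCCCCCC(=O)c2c(OC)ccc(-c3cc(OC)c(OC)cc3CCCCCCCO)c2OC)cc1OC | intermediate
22 | 7-(2-{3-[9-(3,4-dimethoxyphenyl)nonanoyl]-2,4-dimethoxyphenyl}-4,5-dimethoxyphenyl)heptanal | COc1ccc(CCCCCCCCC(=O)c2c(OC)ccc(-c3cc(OC)c(OC)cc3CCCCCCC=O)c2OC)cc1OC | intermediate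
23 | lithium enolate of 13 (not isolated) | [Li]OC(=C)c1c(OC)cccc1OC | intermediate
24 | aldol adduct of 13 and 22, 3-hydroxynonan-1-one (racemic) | COc1ccc(CCCCCCCCC(=O)c2c(OC)ccc(-c3cc(OC)c(OC)cc3CCCCCCC(O)CC(=O)c4c(OC)cccc4OC)c2OC)cc1OC | intermediate
25 | methanesulfonate of 24 (racemic, not isolated) | COc1ccc(CCCCCCCCC(=O)c2c(OC)ccc(-c3cc(OC)c(OC)cc3CCCCCCC(OS(C)(=O)=O)CC(=O)c4c(OC)cccc4OC)c2OC)cc1OC | intermediate
26 | (E)-enone from 24 | COc1ccc(CCCCCCCCC(=O)c2c(OC)ccc(-c3cc(OC)c(OC)cc3CCCCCC/C=C/C(=O)c4c(OC)cccc4OC)c2OC)cc1OC | intermediate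
27 | giganteone A octamethyl ether | COc1ccc(CCCCCCCCC(=O)c2c(OC)ccc(-c3cc(OC)c(OC)cc3CCCCCCCCC(=O)c4c(OC)cccc4OC)c2OC)cc1OC | intermediate
28 | giganteone A octakis(dibromoboryl) ether (idealised aryl borate, not isolated) | BrB(Br)Oc1ccc(CCCCCCCCC(=O)c2c(OB(Br)Br)ccc(-c3cc(OB(Br)Br)c(OB(Br)Br)cc3CCCCCCCCC(=O)c4c(OB(Br)Br)cccc4OB(Br)Br)c2OB(Br)Br)cc1OB(Br)Br | intermediate
29 | giganteone A | O=C(CCCCCCCCc1cc(O)c(O)cc1-c1ccc(O)c(C(=O)CCCCCCCCc2ccc(O)c(O)c2)c1O)c1c(O)cccc1O | target

## Step count and risk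

Total steps: 19. Longest linear sequence: 17 (steps 1–4, 6–8, 10–19).

**Most likely to fail, first: step 16 (aldol on the keto aldehyde).**
- Risk: proton transfer to the aldehyde or to the ketone of 22, or retro-aldol cleavage.
- The fallback sets out from 13 (with 22 as partner) and comes back at 24.
- Ketone 13 is silylated with TMSOTf/Et3N in CH2Cl2 at 0 °C to the trimethylsilyl enol ether F2.
- F2 is then added to 22 in a Mukaiyama aldol reaction (BF3·OEt2, CH2Cl2, −78 °C, aqueous NaHCO3 work-up) to give 24.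
- The nucleophile is now neutral and the aldehyde is activated by a Lewis acid, so no base is present to enolise either carbonyl group of 22.

**Second: step 10 (hindered, electron-rich Suzuki coupling).**
- Risk: protodeboronation of 12 or slow transmetallation.
- The fallback sets out from 10 and comes back at 15.
- Bromide 10 is lithiated as before to 11 and transmetallated with ZnCl2 (THF, −78 °C → rt) to the arylzinc chloride F1.
- F1 is joined to bromoketone 14 by a Negishi coupling (Pd2(dba)3/SPhos or Pd-PEPPSI-IPr, THF, 50 °C).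
- This path has no boronate and no aqueous base, and the arylzinc tolerates the enolisable ketone.

**Third: step 19 (eightfold demethylation and isolation of an air-sensitive octaphenol).**
- Risk: incomplete cleavage, persistent boron chelates, or loss on purification.
- The fallback sets out from 27 and comes back at 29.
- Ether 27 is cleaved by neutral silyl transfer with TMSI (16 equiv, CHCl3, 55 °C, sealed, dark) to the octakis(trimethylsilyl) ether F3.
- F3 is methanolysed at rt, and the crude phenol is not purified. It is peracetylated directly (Ac2O, pyridine, cat. DMAP) to the air-stable octaacetate F4.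
- F4 is chromatographed or crystallised free of partly methylated material, then released by acid methanolysis (cat. AcCl in MeOH, 40 °C, argon) to give pure 29.

## Further compounds

F1 | step 10 | [2-(7-{[tert-butyl(dimethyl)silyl]oxy}heptyl)-4,5-dimethoxyphenyl]zinc chloride | COc1cc([Zn]Cl)c(CCCCCCCO[Si](C)(C)C(C)(C)C)cc1OC
F2 | step 16 | {[1-(2,6-dimethoxyphenyl)ethenyl]oxy}trimethylsilane | C=C(O[Si](C)(C)C)c1c(OC)cccc1OC
F3 | step 19 | giganteone A octakis(trimethylsilyl) ether | C[Si](C)(C)Oc1ccc(CCCCCCCCC(=O)c2c(O[Si](C)(C)C)ccc(-c3cc(O[Si](C)(C)C)c(O[Si](C)(C)C)cc3CCCCCCCCC(=O)c4c(O[Si](C)(C)C)cccc4O[Si](C)(C)C)c2O[Si](C)(C)C)cc1O[Si](C)(C)C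
F4 | step 19 | giganteone A octaacetate | CC(=O)Oc1ccc(CCCCCCCCC(=O)c2c(OC(C)=O)ccc(-c3cc(OC(C)=O)c(OC(C)=O)cc3CCCCCCCCC(=O)c4c(OC(C)=O)cccc4OC(C)=O)c2OC(C)=O)cc1OC(C)=O
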